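West has the charge of oak and larch, and a plug-flow tube is a closed flask read along its length, so those two read as one, carried on past west's last reading.

| flask | starting material | protic impurity | remark | time |
|---|---|---|---|---|
| west | 10 mM | 3 mM | run made earlier |  |
| south | 10 mM | 1.5 mM | run made earlier |  |
| south-west | 10 mM | 2.2 mM | run made earlier |  |
| north-east | 5 mM | 3 mM | run made earlier |  |
| elm | 10 mM (fed, over 80.0 min) | 3.00 mM | all but starting material at the start; starting material goes in evenly over 80.0 min, the run ends at 80 min | 80 min |
| oak | 10 mM | 3.00 mM | a closed flask charged with all of it at once and left for 80 min | 80 min |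
| larch | 10 mM | 3.00 mM | a tube with plug flow, the mixed feed as stated, residence time 80 min | 80 min |
| alder | 10 mM | 3.00 mM | a single well-mixed tank run continuously and read at steady state, 80 min in it on average |  |

| run | time / min | ring / % | open dimer / % | starting material / % |
|---|---|---|---|---|
| west | 6.00 | 4 | 19 | 51 |
| west | 15.0 | 12 | 24 | 34 |
| west | 30.0 | 25 | 24 | 19 |
| west | 50.0 | 32 | 21 | 16 |
| south | 5.00 | 11 | 15 | 61 |
| south | 12.0 | 15 | 28 | 43 |
| south | 30.0 | 29 | 29 | 26 |
| south | 60.0 | 38 | 27 | 18 |
| south-west | 5.00 | 9 | 18 | 59 |
| south-west | 12.0 | 17 | 28 | 37 |
| south-west | 30.0 | 26 | 29 | 25 |
| south-west | 60.0 | 39 | 23 | 18 |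
| north-east | 8.00 | 7 | 10 | 43 |
| north-east | 25.0 | 21 | 13 | 18 |
| north-east | 40.0 | 25 | 8 | 11 |
| north-east | 60.0 | 31 | 11 | 7 |

(readings scatter by 2 percentage points)

- percentages count the starting material that a species holds: one open dimer counts as two
- the stated concentrations are those of everything mixed, before any reaction; amounts are the same in each set-up
- the feed brings no volume worth counting
- the earlier runs were made in a closed, stirred flask

* the set-up with the highest share of ring in all that became ring or open dimer, at the outlet or at the end ("none" if the first two lie within 2 percentage points) (elm / oak / larch / alder / none)
* share of ring in all that became ring or open dimer, at the outlet or at the end, elm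
* share of ring in all that became ring or open dimer, at the outlet or at the end, oak
* share of ring in all that became ring or open dimer, at the outlet or at the end, larch
* share of ring in all that became ring or open dimer, at the outlet or at the end, alder

I take ring as first order in [starting material] and open dimer as second. The first readings of west, south and south-west pool to ring 24.0% against open dimer 52.0%, at a mean [starting material] of 7.85 mM. Their ratio times that mean gives 3.62 mM, which I call the tie level, the [starting material] at which ring and open dimer form equally fast. Ring's part of fresh product, the instantaneous selectivity, is then one over one plus [starting material] divided by the tie level.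

West starts at 10 mM, where that part is 26.6%, and [starting material] falls by about 0.817 mM min⁻¹ over the first 6.00 min. It crosses the tie level before 15.0 min, reading 3.40 mM there. The loss bends by 15.0 min: the missing balance reads 26.0% at 6.00 min, 30.0% at 15.0 min and 31.0% at 50.0 min, against 30.0% as the impurity's equivalents, so protic impurity looks like the limiting reagent of that loss. At the last reading [starting material] stands at 1.60 mM, giving fresh product 69.4% ring, while the collected share reads 60.4%. Fresh product there is richer in ring than the collected share, so I expect the share in oak and larch to go on rising past that reading.

The forecast gives elm 65%, oak 67%, larch 67% and alder 71%: “Alder is expected best, modestly”. Its tank level of 2.25 mM stands under my tie level of 3.62 mM, but that does not rank the set-ups, and I take the ranking from the forecast.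

Alder comes out best at 76.2%, 5.2 percentage points above the forecast, with oak and larch at 71.5% and elm at 68.6%.

    2 starting material ⇌ open dimer (K = 200 M⁻¹, k = 3.30 M⁻¹ min⁻¹)
    starting material → ring (k = 0.0210 min⁻¹)
    starting material + protic impurity → quenched substrate (k = 36.0 M⁻¹ min⁻¹)

Elm ends at 2.95 mM of starting material, which gives fresh product 55.1% ring against its collected 68.6%. The neighbour fed 40 mM the same way ends at 9.15 mM, which gives 28.4%. Its collected share is 39.3%, with ring 27.4% against open dimer 42.2%.

The readings stem from a simulated flask with constants of no real substance, and the scatter is random.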